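**Retrosynthetic overview**

1. Target ⇒ (global deprotection) its tetraacetate / bis-silyl ether. Ring numbering used below: cyclohexene C1 carries the chalcone aryl, C2=C3(Me), C4H2, C5 carries the resorcinol ring, C6 carries the chromenoyl ketone.
2. Two disconnections are made in one flask. The ketone C(=O)–C6 bond comes from Rh-catalysed hydroacylation of an arylacetylene by a chromene salicylaldehyde, which gives a 2'-hydroxychalcone. The C1–C6 and C4–C5 ring bonds come from an endo [4+2] of that enone with a dehydroprenyl-chalcone diene on a chiral boron template.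
3. Enabling feature: the free phenolic OH on C5 of the 2H-chromene ring, ortho to the carbonyl carbon attached at C6 (an O–C5–C6–C=O salicyloyl unit). It chelates Rh for the aldehyde C–H activation and then, together with the new ketone oxygen, chelates boron for the cycloaddition.
4. Ring order: the pyran ring of the chromene first (condensation / oxa-6π on 2,4-dihydroxybenzaldehyde), the cyclohexene ring last, in the key step. All benzene rings are bought.
5. Fragments: the arylacetylene by silylation / Colvin homologation of the same aldehyde; the diene from 2,4-dihydroxyacetophenone by iodination, Claisen–Schmidt condensation and Suzuki coupling.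

Key step: step 12

The VANOL enantiomer is chosen so that its boron complex, by shielding one enone face, delivers the (1S,5S,6R) adduct.

**Route**

Step 1
Reactants: 1 2,4-dihydroxybenzaldehyde; 2 3-methylbut-2-enal
Product: 3 5-hydroxy-2,2-dimethyl-2H-chromene-6-carbaldehyde
Conditions: ethylenediammonium diacetate (20 mol %), xylene, reflux
Reagents that add atoms: none
Why: Amine-catalysed Knoevenagel-type condensation at the ring carbon between the two oxygens, then oxa-6π electrocyclisation of the o-quinone methide, closes the 2H-pyran ring on the 4-oxygen while the 2-OH stays hydrogen-bonded to the formyl group; no stereocentre is formed.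

Step 2
Reactants: 1 2,4-dihydroxybenzaldehyde
Product: 4 2,4-bis[(tert-butyldimethylsilyl)oxy]benzaldehyde
Conditions: TBSCl, imidazole, DMF, rt
Reagents that add atoms: tert-butyldimethylsilyl chloride, CC(C)(C)[Si](C)(C)Cl
Why: Standard silylation of both phenols gives aryl silyl ethers that are inert to LDA in the next step and to Rh(I) in the key step.

Step 3
Reactants: 4 2,4-bis[(tert-butyldimethylsilyl)oxy]benzaldehyde
Product: 5 1-ethynyl-2,4-bis[(tert-butyldimethylsilyl)oxy]benzene
Conditions: TMSCHN2, LDA, THF, −78 °C to rt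
Reagents that add atoms: trimethylsilyldiazomethane, C[Si](C)(C)C=[N+]=[N-]
Why: Colvin homologation: lithiated trimethylsilyldiazomethane adds to the aldehyde, Peterson elimination and loss of N2 give an alkylidene carbene, and its 1,2-H shift delivers the terminal alkyne.

Step 4
Reactants: 6 1-(2,4-dihydroxyphenyl)ethan-1-one
Product: 7 1-(2,4-dihydroxy-3-iodophenyl)ethan-1-one
Conditions: I2, HIO3, EtOH/H2O, 40 °C
Reagents that add atoms: iodine, II; iodic acid, O[I](=O)=O
Why: Electrophilic aromatic iodination at the doubly activated carbon flanked by the two hydroxyls, which should be favoured over C5.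

Step 5
Reactants: 7 1-(2,4-dihydroxy-3-iodophenyl)ethan-1-one
Product: 8 1-[2-hydroxy-3-iodo-4-(methoxymethoxy)phenyl]ethan-1-one
Conditions: MOMCl, K2CO3, acetone, rt
Reagents that add atoms: chloromethyl methyl ether, COCCl
Why: Williamson-type O-alkylation of the more acidic, non-chelated 4-OH; the 2-OH is hydrogen-bonded to the acetyl group and stays free.

Step 6
Reactants: 1 2,4-dihydroxybenzaldehyde
Product: 9 2,4-bis(methoxymethoxy)benzaldehyde
Conditions: NaH, MOMCl, DMF, 0 °C to rt
Reagents that add atoms: chloromethyl methyl ether, COCCl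
Why: O-alkylation of both sodium phenoxides gives the base-stable bis-MOM ether needed for the aldol step.

Step 7
Reactants: 8 1-[2-hydroxy-3-iodo-4-(methoxymethoxy)phenyl]ethan-1-one; 9 2,4-bis(methoxymethoxy)benzaldehyde
Product: 10 (E)-3-[2,4-bis(methoxymethoxy)phenyl]-1-[2-hydroxy-3-iodo-4-(methoxymethoxy)phenyl]prop-2-en-1-one
Conditions: KOH (50 % aq.), EtOH, rt; then HCl to pH 3
Reagents that add atoms: none
Why: Claisen–Schmidt condensation; E1cB dehydration of the aldol gives the conjugated E-enone.

Step 8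
Reactants: 10 (E)-3-[2,4-bis(methoxymethoxy)phenyl]-1-[2-hydroxy-3-iodo-4-(methoxymethoxy)phenyl]prop-2-en-1-one
Product: 11 (E)-1-(2,4-dihydroxy-3-iodophenyl)-3-(2,4-dihydroxyphenyl)prop-2-en-1-one
Conditions: 3 M HCl, MeOH, 50 °C
Reagents that add atoms: none
Why: Acid-catalysed acetal exchange with methanol removes the three MOM groups, and the aryl iodide and the E-enone should survive dilute acid at this temperature.

Step 9
Reactants: 11 (E)-1-(2,4-dihydroxy-3-iodophenyl)-3-(2,4-dihydroxyphenyl)prop-2-en-1-one
Product: 12 (E)-1-(2,4-diacetoxy-3-iodophenyl)-3-(2,4-diacetoxyphenyl)prop-2-en-1-one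
Conditions: Ac2O, pyridine, DMAP (cat.), CH2Cl2, rt
Reagents that add atoms: acetic anhydride, CC(=O)OC(C)=O
Why: DMAP-catalysed acylation of all four phenols; the 2'-acetate also removes the OH/C=O chelation site that would otherwise let this enone act as a boron-activated dienophile in step 12.

Step 10
Reactants: 13 2-methylbut-1-en-3-yne
Product: 14 (E)-4,4,5,5-tetramethyl-2-(3-methylbuta-1,3-dien-1-yl)-1,3,2-dioxaborolane
Conditions: pinacolborane, Cp2Zr(H)Cl (5 mol %), Et3N (10 mol %), neat, 50 °C
Reagents that add atoms: pinacolborane, [H]B1OC(C)(C)C(C)(C)O1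
Why: Zirconium-catalysed syn hydroboration of the terminal alkyne with anti-Markovnikov regiochemistry gives the E-dienyl boronate and leaves the 1,1-disubstituted alkene untouched.

Step 11
Reactants: 12 (E)-1-(2,4-diacetoxy-3-iodophenyl)-3-(2,4-diacetoxyphenyl)prop-2-en-1-one; 14 (E)-4,4,5,5-tetramethyl-2-(3-methylbuta-1,3-dien-1-yl)-1,3,2-dioxaborolane
Product: 15 (E)-1-{2,4-diacetoxy-3-[(E)-3-methylbuta-1,3-dien-1-yl]phenyl}-3-(2,4-diacetoxyphenyl)prop-2-en-1-one
Conditions: Pd(dppf)Cl2 (5 mol %), CsF, 1,4-dioxane, 70 °C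
Reagents that add atoms: none
Why: Suzuki–Miyaura coupling with retention of the E geometry of the alkenyl boronate; anhydrous fluoride activation should spare the aryl acetates.

Step 12
Reactants: 3 5-hydroxy-2,2-dimethyl-2H-chromene-6-carbaldehyde; 5 1-ethynyl-2,4-bis[(tert-butyldimethylsilyl)oxy]benzene; 15 (E)-1-{2,4-diacetoxy-3-[(E)-3-methylbuta-1,3-dien-1-yl]phenyl}-3-(2,4-diacetoxyphenyl)prop-2-en-1-one
Product: 17 (E)-1-{2,4-diacetoxy-3-[(1S,5S,6R)-5-{2,4-bis[(tert-butyldimethylsilyl)oxy]phenyl}-6-(5-hydroxy-2,2-dimethyl-2H-chromene-6-carbonyl)-3-methylcyclohex-2-en-1-yl]phenyl}-3-(2,4-diacetoxyphenyl)prop-2-en-1-one, via 2'-hydroxychalcone 16 (not isolated)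
Conditions: 3 + 5, [Rh(cod)Cl]2 (2.5 mol %), dppf (5 mol %), Na2CO3 (10 mol %), PhMe, 80 °C; then 15 and the complex preformed from VANOL (the antipode that gives 17), BH3·THF and AcOH (1.2 equiv), THF, rt to 40 °C; aqueous work-up
Reagents that add atoms: none
Why: Rh(I) adds into the aldehyde C–H of 3 through the five-membered O,C-chelate offered by the C5 phenoxide (which also suppresses decarbonylation), the alkyne of 5 inserts into Rh–H with Rh on the terminal carbon, and C–C reductive elimination gives E-enone 16 by syn H/acyl addition, so the C(acyl)–C bond is made here; the closest known reaction type is the Rh-catalysed hydroacylation of alkynes with salicylaldehydes. The same phenol, now paired with the new ketone oxygen of 16, binds the chiral boron complex, and the activated enone undergoes a concerted intermolecular [4+2] with 15, the closest known reaction type being the boron-templated enantioselective Diels–Alder reaction of 2'-hydroxychalcones. The cyclohexene ring is closed by this suprafacial [4+2] in the endo mode (aroyl group under the diene), forming C1–C6 and C4–C5. The C5/C6 trans relation follows from the E geometry of 16, the C1/C6 cis relation from the endo transition state, and the absolute sense from the VANOL ligand on boron, which shields one face of the chelated enone. The step needs linear regioselectivity in the hydroacylation (secured by the chelate and the bulky ortho-silyloxy group next to the internal alkyne carbon), "ortho/para" regioselectivity in the cycloaddition (secured by the 1-aryl and 3-methyl donors, which both put the largest HOMO coefficient on the CH2 terminus), and chemoselectivity for the enone of 16 over that of 15 (secured by the 2'-OAc of 15, which cannot chelate boron); 15 is added only after the Rh stage so that Rh–H never meets the diene. Endo/exo control is the weakest point, and the exo (all-trans) isomer, if formed, should be removed by chromatography.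

Step 13
Reactants: 17 (E)-1-{2,4-diacetoxy-3-[(1S,5S,6R)-5-{2,4-bis[(tert-butyldimethylsilyl)oxy]phenyl}-6-(5-hydroxy-2,2-dimethyl-2H-chromene-6-carbonyl)-3-methylcyclohex-2-en-1-yl]phenyl}-3-(2,4-diacetoxyphenyl)prop-2-en-1-one
Product: 18 (E)-1-{3-[(1S,5S,6R)-5-(2,4-dihydroxyphenyl)-6-(5-hydroxy-2,2-dimethyl-2H-chromene-6-carbonyl)-3-methylcyclohex-2-en-1-yl]-2,4-dihydroxyphenyl}-3-(2,4-dihydroxyphenyl)prop-2-en-1-one
Conditions: K2CO3, MeOH, 0 °C to rt; then aq. NH4Cl
Reagents that add atoms: none
Why: Base-mediated methanolysis cleaves the four aryl acetates and the two aryl silyl ethers in one operation; short contact at low temperature should leave the only epimerisable centre (C6–H, alpha to the ketone) and the other two stereocentres untouched.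

**Compound list**

1 | 2,4-dihydroxybenzaldehyde | O=Cc1ccc(O)cc1O | starting material
2 | 3-methylbut-2-enal | CC(C)=CC=O | starting material
3 | 5-hydroxy-2,2-dimethyl-2H-chromene-6-carbaldehyde | CC1(C)C=Cc2c(O1)ccc(C=O)c2O | intermediate
4 | 2,4-bis[(tert-butyldimethylsilyl)oxy]benzaldehyde | O=Cc1ccc(O[Si](C)(C)C(C)(C)C)cc1O[Si](C)(C)C(C)(C)C | intermediate
5 | 1-ethynyl-2,4-bis[(tert-butyldimethylsilyl)oxy]benzene | C#Cc1ccc(O[Si](C)(C)C(C)(C)C)cc1O[Si](C)(C)C(C)(C)C | intermediate
6 | 1-(2,4-dihydroxyphenyl)ethan-1-one | CC(=O)c1ccc(O)cc1O | starting material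
7 | 1-(2,4-dihydroxy-3-iodophenyl)ethan-1-one | CC(=O)c1ccc(O)c(I)c1O | intermediate
8 | 1-[2-hydroxy-3-iodo-4-(methoxymethoxy)phenyl]ethan-1-one | CC(=O)c1ccc(OCOC)c(I)c1O | intermediate
9 | 2,4-bis(methoxymethoxy)benzaldehyde | COCOc1ccc(C=O)c(OCOC)c1 | intermediate
10 | (E)-3-[2,4-bis(methoxymethoxy)phenyl]-1-[2-hydroxy-3-iodo-4-(methoxymethoxy)phenyl]prop-2-en-1-one | COCOc1ccc(/C=C/C(=O)c2ccc(OCOC)c(I)c2O)c(OCOC)c1 | intermediate
11 | (E)-1-(2,4-dihydroxy-3-iodophenyl)-3-(2,4-dihydroxyphenyl)prop-2-en-1-one | O=C(/C=C/c1ccc(O)cc1O)c1ccc(O)c(I)c1O | intermediate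
12 | (E)-1-(2,4-diacetoxy-3-iodophenyl)-3-(2,4-diacetoxyphenyl)prop-2-en-1-one | CC(=O)Oc1ccc(/C=C/C(=O)c2ccc(OC(C)=O)c(I)c2OC(C)=O)c(OC(C)=O)c1 | intermediate
13 | 2-methylbut-1-en-3-yne | CC(=C)C#C | starting material
14 | (E)-4,4,5,5-tetramethyl-2-(3-methylbuta-1,3-dien-1-yl)-1,3,2-dioxaborolane | CC(=C)/C=C/B1OC(C)(C)C(C)(C)O1 | intermediate
15 | (E)-1-{2,4-diacetoxy-3-[(E)-3-methylbuta-1,3-dien-1-yl]phenyl}-3-(2,4-diacetoxyphenyl)prop-2-en-1-one | CC(=C)/C=C/c1c(OC(C)=O)ccc(C(=O)/C=C/c2ccc(OC(C)=O)cc2OC(C)=O)c1OC(C)=O | intermediate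
16 | (E)-3-{2,4-bis[(tert-butyldimethylsilyl)oxy]phenyl}-1-(5-hydroxy-2,2-dimethyl-2H-chromen-6-yl)prop-2-en-1-one | O=C(/C=C/c1ccc(O[Si](C)(C)C(C)(C)C)cc1O[Si](C)(C)C(C)(C)C)c1ccc2OC(C)(C)C=Cc2c1O | intermediate
17 | (E)-1-{2,4-diacetoxy-3-[(1S,5S,6R)-5-{2,4-bis[(tert-butyldimethylsilyl)oxy]phenyl}-6-(5-hydroxy-2,2-dimethyl-2H-chromene-6-carbonyl)-3-methylcyclohex-2-en-1-yl]phenyl}-3-(2,4-diacetoxyphenyl)prop-2-en-1-one | CC1=C[C@H](c2c(OC(C)=O)ccc(C(=O)/C=C/c3ccc(OC(C)=O)cc3OC(C)=O)c2OC(C)=O)[C@H](C(=O)c2ccc3c(c2O)C=CC(C)(C)O3)[C@@H](c2ccc(O[Si](C)(C)C(C)(C)C)cc2O[Si](C)(C)C(C)(C)C)C1 | intermediate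
18 | (E)-1-{3-[(1S,5S,6R)-5-(2,4-dihydroxyphenyl)-6-(5-hydroxy-2,2-dimethyl-2H-chromene-6-carbonyl)-3-methylcyclohex-2-en-1-yl]-2,4-dihydroxyphenyl}-3-(2,4-dihydroxyphenyl)prop-2-en-1-one | CC1=C[C@H](c2c(O)ccc(C(=O)/C=C/c3ccc(O)cc3O)c2O)[C@H](C(=O)c2ccc3c(c2O)C=CC(C)(C)O3)[C@@H](c2ccc(O)cc2O)C1 | target

**Step count and risks**

Total step count: 13. Longest linear sequence: 8 steps (6 → 18 through steps 4, 5, 7, 8, 9, 11, 12 and 13).

Steps most likely to fail:

Step 12. The alkyne may insert with the wrong regiochemistry (acyl delivered to the internal carbon) or oligomerise on Rh, carried-over Rh/phosphine may interfere with the boron template, and endo/exo discrimination in the cycloaddition may be weak. The fallback makes the same C(acyl)–C bond by carbonyl addition and separates the two events. It sets out from 3 and 5: 5 is deprotonated with n-BuLi (THF, −78 °C) and the lithium acetylide is added to 3, previously converted into its sodium phenoxide with NaH. This should give racemic 1-(5-hydroxy-2,2-dimethyl-2H-chromen-6-yl)-3-{2,4-bis[(tert-butyldimethylsilyl)oxy]phenyl}prop-2-yn-1-ol F1. A redox isomerisation of the propargylic alcohol (indenyl-ruthenium catalyst with In(OTf)3, or DABCO for this 1,3-diaryl case) should then give the E-enone. The fallback comes back to the route at 16, which is now isolated and purified and submitted to the boron-mediated cycloaddition with 15 as a separate operation to reach 17; temperature and ligand can then be tuned for endo selectivity without regard to the Rh stage.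

Step 11. Protodeboronation or polymerisation of the dienyl boronate may outrun transmetalation at the doubly ortho-substituted aryl-palladium species, and fluoride may start to cleave acetates. The fallback avoids the boronate and builds the diene in two stages from 12. Heck reaction of 12 with 2-methylbut-3-en-2-ol (Pd(OAc)2, P(o-tol)3, Et3N, MeCN, 80 °C) should give (E)-1-{2,4-diacetoxy-3-[(E)-3-hydroxy-3-methylbut-1-en-1-yl]phenyl}-3-(2,4-diacetoxyphenyl)prop-2-en-1-one F2. Dehydration of the tertiary allylic alcohol (MsCl, Et3N, CH2Cl2, 0 °C to rt), which can only eliminate towards a methyl group, returns to the route at 15.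

Step 13. Epimerisation at the ketone alpha-carbon (C6), or oxa-Michael closure of the 2'-hydroxychalcone to a flavanone, may occur during carbonate methanolysis. The fallback uses two orthogonal, non-basic cleavages starting from 17. HF·pyridine (THF, 0 °C) removes the two silyl groups to give (E)-1-{2,4-diacetoxy-3-[(1S,5S,6R)-5-(2,4-dihydroxyphenyl)-6-(5-hydroxy-2,2-dimethyl-2H-chromene-6-carbonyl)-3-methylcyclohex-2-en-1-yl]phenyl}-3-(2,4-diacetoxyphenyl)prop-2-en-1-one F3. Neutral deacetylation of the aryl acetates with NH4OAc in aqueous MeOH at rt then returns to the route at 18.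

Further compounds
F1 | step 12 | 1-(5-hydroxy-2,2-dimethyl-2H-chromen-6-yl)-3-{2,4-bis[(tert-butyldimethylsilyl)oxy]phenyl}prop-2-yn-1-ol (racemic) | OC(C#Cc1ccc(O[Si](C)(C)C(C)(C)C)cc1O[Si](C)(C)C(C)(C)C)c1ccc2OC(C)(C)C=Cc2c1O
F2 | step 11 | (E)-1-{2,4-diacetoxy-3-[(E)-3-hydroxy-3-methylbut-1-en-1-yl]phenyl}-3-(2,4-diacetoxyphenyl)prop-2-en-1-one | CC(C)(O)/C=C/c1c(OC(C)=O)ccc(C(=O)/C=C/c2ccc(OC(C)=O)cc2OC(C)=O)c1OC(C)=O
F3 | step 13 | (E)-1-{2,4-diacetoxy-3-[(1S,5S,6R)-5-(2,4-dihydroxyphenyl)-6-(5-hydroxy-2,2-dimethyl-2H-chromene-6-carbonyl)-3-methylcyclohex-2-en-1-yl]phenyl}-3-(2,4-diacetoxyphenyl)prop-2-en-1-one | CC1=C[C@H](c2c(OC(C)=O)ccc(C(=O)/C=C/c3ccc(OC(C)=O)cc3OC(C)=O)c2OC(C)=O)[C@H](C(=O)c2ccc3c(c2O)C=CC(C)(C)O3)[C@@H](c2ccc(O)cc2O)C1
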